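## Retrosynthetic overview

Target numbering (octahydroinden-2-one): C1 carries the acetoxyethyl chain (C1'), C2 is the ketone, C4 the methylidene, C5 the enoate, C6 the methylbutanoate, C7 the isopropyl group.

1. The C5 enoate comes from esterification after allylic oxidation of the exocyclic methylene; the C1 side chain comes from a syn-aldol of a regiodefined C1=C2 silyl enol ether with acetaldehyde.
2. The six-membered ring is formed last, at C5–C6, by a visible-light ketyl/allylsilane radical–polar crossover cyclisation of an aldehyde (key step).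
3. The C7–C7a bond comes from a Mukaiyama–Michael addition of an isovaleraldehyde enol silane to a 4-substituted cyclopentenone, anti to the C4 substituent; this fixes the trans ring fusion.
4. The cyclopentenone comes from (R)-4-silyloxycyclopentenone by cuprate addition/elimination; the five-membered ring is bought.
5. Bought stereocentres: C4 of compound 1 (relayed to all ring centres and C1') and (S)-2-methylbutanoic acid.

Assumption: compounds 1, 2, 11 and 18 are bought as the single isomers shown.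

## Route

Step 1
Reactants: 1 (R)-4-[(tert-butyldimethylsilyl)oxy]cyclopent-2-en-1-one; 2 (2-bromoallyl)trimethylsilane
Product: 5 (R)-4-[3-(trimethylsilyl)prop-1-en-2-yl]cyclopent-2-en-1-one, via vinyl Grignard reagent 3 (not isolated), via β-silyloxy ketone 4 (not isolated)
Conditions: 2, Mg, THF; CuBr·SMe2 (10 mol%), then 1, −78 °C; AcOH (1.2 equiv), then DBU (2 equiv), −78 → 0 °C, short
Reagents that add atoms: none
Why: Copper-catalysed conjugate addition of the vinyl Grignard occurs anti to the C4 silyloxy group, and E1cB loss of silanol then gives the 4-substituted enone, so the bought stereocentre is relayed to the new C4 (future C3a) (conjugate addition–β-elimination).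

Step 2
Reactants: 6 3-methylbutanal
Product: 7 (Z)-tert-butyldimethyl[(3-methylbut-1-en-1-yl)oxy]silane
Conditions: TBSOTf, Et3N, CH2Cl2, 0 °C → rt
Reagents that add atoms: tert-butyldimethylsilyl trifluoromethanesulfonate CC(C)(C)[Si](C)(C)OS(=O)(=O)C(F)(F)F
Why: Soft enolisation/O-silylation of the aldehyde gives the enol silane (silyl enol ether formation); no stereocentre is formed.

Step 3
Reactants: 5 (R)-4-[3-(trimethylsilyl)prop-1-en-2-yl]cyclopent-2-en-1-one; 7 (Z)-tert-butyldimethyl[(3-methylbut-1-en-1-yl)oxy]silane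
Product: 8 (2S)-2-[(1S,5R)-3-[(tert-butyldimethylsilyl)oxy]-5-[3-(trimethylsilyl)prop-1-en-2-yl]cyclopent-2-en-1-yl]-3-methylbutanal
Conditions: HNTf2 (2 mol%, TBSNTf2 in situ), 7 (2 equiv), CH2Cl2, −78 °C, slow addition of 5; Et3N quench
Reagents that add atoms: none
Why: Mukaiyama–Michael addition anti to the C4 substituent sets the ring carbon (future C7a); an open antiperiplanar transition state with i-Pr away from the ring substituent and H in the crowded sector is expected to set the aldehyde α-carbon (future C7); silyl transfer leaves the regiodefined enol silane.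

Step 4
Reactants: 8 (2S)-2-[(1S,5R)-3-[(tert-butyldimethylsilyl)oxy]-5-[3-(trimethylsilyl)prop-1-en-2-yl]cyclopent-2-en-1-yl]-3-methylbutanal
Product: 10 (3aR,4S,5S,7aR)-2-[(tert-butyldimethylsilyl)oxy]-7-methylidene-4-(propan-2-yl)-3a,4,5,6,7,7a-hexahydro-1H-inden-5-ol, via O-TMS ether 9 (not isolated)
Conditions: fac-Ir(ppy)3 (2 mol%), (PhO)2P(O)OH (20 mol%), MeCN (0.01 M), 450 nm LEDs, rt; then K2CO3, MeOH, 0 °C, brief
Reagents that add atoms: none
Why: Proposed new method: a redox-neutral photoredox "ketyl Sakurai" cyclisation, in which PCET from excited Ir(ppy)3/diphenyl phosphate (effective BDFE about 24 kcal/mol, matched to an aliphatic ketyl O–H) forms the neutral ketyl, which closes 6-endo on the allylsilane terminus through a chair with i-Pr and the hydrogen-bonded OH equatorial (5-exo would need a trans-bicyclo[3.3.0]octane), then Ir(IV) oxidises the β-silyl tertiary radical and loss of Me3Si+ gives the exocyclic methylene regiospecifically; the closest known reaction types are PCET ketyl–olefin coupling and the polar Hosomi–Sakurai allylation, which is expected to favour the axial alcohol instead.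

Step 5
Reactants: 10 (3aR,4S,5S,7aR)-2-[(tert-butyldimethylsilyl)oxy]-7-methylidene-4-(propan-2-yl)-3a,4,5,6,7,7a-hexahydro-1H-inden-5-ol; 11 (S)-2-methylbutanoic acid
Product: 12 (3aR,4S,5S,7aR)-2-[(tert-butyldimethylsilyl)oxy]-7-methylidene-4-(propan-2-yl)-3a,4,5,6,7,7a-hexahydro-1H-inden-5-yl (2S)-2-methylbutanoate
Conditions: 11, DCC, DMAP (cat.), CH2Cl2, 0 °C → rt
Reagents that add atoms: none
Why: Steglich esterification acylates the only free hydroxyl with retention at both the carbinol and the acid α-carbon; the TBS enol ether tolerates these neutral conditions.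

Step 6
Reactants: 12 (3aR,4S,5S,7aR)-2-[(tert-butyldimethylsilyl)oxy]-7-methylidene-4-(propan-2-yl)-3a,4,5,6,7,7a-hexahydro-1H-inden-5-yl (2S)-2-methylbutanoate; 13 acetaldehyde
Product: 16 (1S,3aR,6S,7S,7aR)-1-[(1R)-1-(acetyloxy)ethyl]-4-methylidene-2-oxo-7-(propan-2-yl)octahydro-1H-inden-6-yl (2S)-2-methylbutanoate, via sulfonium enolate 14 (not isolated), via sulfonium aldolate 15 (not isolated)
Conditions: 13 (5 equiv), TASF (1.1 equiv), THF, −78 °C; then Ac2O (3 equiv), −78 → −30 °C; pH 7 buffer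
Reagents that add atoms: acetic anhydride CC(=O)OC(C)=O
Why: Fluoride-promoted aldol of the silyl enol ether (naked enolate, open transition state) gives the syn aldol that lithium enolates of cyclic ketones do not; attack anti to the C7a substituent sets C1, and cold O-acetylation traps the aldolate before retro-aldol or elimination.

Step 7
Reactants: 16 (1S,3aR,6S,7S,7aR)-1-[(1R)-1-(acetyloxy)ethyl]-4-methylidene-2-oxo-7-(propan-2-yl)octahydro-1H-inden-6-yl (2S)-2-methylbutanoate
Product: 17 (1S,3aR,5S,6R,7S,7aR)-1-[(1R)-1-(acetyloxy)ethyl]-5-hydroxy-4-methylidene-2-oxo-7-(propan-2-yl)octahydro-1H-inden-6-yl (2S)-2-methylbutanoate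
Conditions: SeO2 (0.5 equiv), t-BuOOH (3 equiv), CH2Cl2, rt
Reagents that add atoms: selenium dioxide O=[Se]=O (catalytic oxygen carrier); tert-butyl hydroperoxide CC(C)(C)OO (stoichiometric oxygen source)
Why: Allylic oxidation by the SeO2 ene/[2,3]-sigmatropic sequence prefers the ring CH2 over the ring-fusion CH, removes the axial C5–H and returns oxygen to the same face, giving the axial alcohol cis to the C6 ester.

Step 8
Reactants: 17 (1S,3aR,5S,6R,7S,7aR)-1-[(1R)-1-(acetyloxy)ethyl]-5-hydroxy-4-methylidene-2-oxo-7-(propan-2-yl)octahydro-1H-inden-6-yl (2S)-2-methylbutanoate; 18 (E)-3-methylpent-2-enoic acid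
Product: 19 (1S,3aR,5S,6R,7S,7aR)-1-[(1R)-1-(acetyloxy)ethyl]-4-methylidene-6-{[(2S)-2-methylbutanoyl]oxy}-2-oxo-7-(propan-2-yl)octahydro-1H-inden-5-yl (2E)-3-methylpent-2-enoate
Conditions: 18, DCC, DMAP (0.2 equiv), CH2Cl2, 0 °C → rt
Reagents that add atoms: none
Why: Steglich esterification of the allylic alcohol proceeds with retention; low temperature and little DMAP limit acyl migration across the cis-diol and E/Z or deconjugative isomerisation of the enoate.

## Compound list

1 | (R)-4-[(tert-butyldimethylsilyl)oxy]cyclopent-2-en-1-one | O=C1C=C[C@H](O[Si](C)(C)C(C)(C)C)C1 | starting material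
2 | (2-bromoallyl)trimethylsilane | C=C(Br)C[Si](C)(C)C | starting material
3 | [3-(trimethylsilyl)prop-1-en-2-yl]magnesium bromide | C=C([Mg]Br)C[Si](C)(C)C | intermediate
4 | (3S,4R)-4-[(tert-butyldimethylsilyl)oxy]-3-[3-(trimethylsilyl)prop-1-en-2-yl]cyclopentan-1-one | C=C(C[Si](C)(C)C)[C@@H]1CC(=O)C[C@H]1O[Si](C)(C)C(C)(C)C | intermediate
5 | (R)-4-[3-(trimethylsilyl)prop-1-en-2-yl]cyclopent-2-en-1-one | C=C(C[Si](C)(C)C)[C@@H]1CC(=O)C=C1 | intermediate
6 | 3-methylbutanal | CC(C)CC=O | starting material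
7 | (Z)-tert-butyldimethyl[(3-methylbut-1-en-1-yl)oxy]silane | CC(C)/C=C\O[Si](C)(C)C(C)(C)C | intermediate
8 | (2S)-2-[(1S,5R)-3-[(tert-butyldimethylsilyl)oxy]-5-[3-(trimethylsilyl)prop-1-en-2-yl]cyclopent-2-en-1-yl]-3-methylbutanal | C=C(C[Si](C)(C)C)[C@@H]1CC(O[Si](C)(C)C(C)(C)C)=C[C@H]1[C@H](C(C)C)C=O | intermediate
9 | tert-butyldimethyl{[(3aR,4S,5S,7aR)-7-methylidene-4-(propan-2-yl)-5-[(trimethylsilyl)oxy]-3a,4,5,6,7,7a-hexahydro-1H-inden-2-yl]oxy}silane | C=C1[C@@H]2CC(O[Si](C)(C)C(C)(C)C)=C[C@H]2[C@H](C(C)C)[C@@H](O[Si](C)(C)C)C1 | intermediate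
10 | (3aR,4S,5S,7aR)-2-[(tert-butyldimethylsilyl)oxy]-7-methylidene-4-(propan-2-yl)-3a,4,5,6,7,7a-hexahydro-1H-inden-5-ol | C=C1[C@@H]2CC(O[Si](C)(C)C(C)(C)C)=C[C@H]2[C@H](C(C)C)[C@@H](O)C1 | intermediate
11 | (S)-2-methylbutanoic acid | CC[C@H](C)C(=O)O | starting material
12 | (3aR,4S,5S,7aR)-2-[(tert-butyldimethylsilyl)oxy]-7-methylidene-4-(propan-2-yl)-3a,4,5,6,7,7a-hexahydro-1H-inden-5-yl (2S)-2-methylbutanoate | C=C1[C@@H]2CC(O[Si](C)(C)C(C)(C)C)=C[C@H]2[C@H](C(C)C)[C@@H](OC(=O)[C@@H](C)CC)C1 | intermediate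
13 | acetaldehyde | CC=O | starting material
14 | tris(dimethylamino)sulfonium (3aR,4S,5S,7aR)-7-methylidene-5-{[(2S)-2-methylbutanoyl]oxy}-4-(propan-2-yl)-3a,4,5,6,7,7a-hexahydro-1H-inden-2-olate | C=C1[C@@H]2CC([O-])=C[C@H]2[C@H](C(C)C)[C@@H](OC(=O)[C@@H](C)CC)C1.CN(C)[S+](N(C)C)N(C)C | intermediate
15 | tris(dimethylamino)sulfonium (1R)-1-[(1S,3aR,6S,7S,7aR)-4-methylidene-6-{[(2S)-2-methylbutanoyl]oxy}-2-oxo-7-(propan-2-yl)octahydro-1H-inden-1-yl]ethan-1-olate | C=C1[C@@H]2CC(=O)[C@H]([C@@H](C)[O-])[C@H]2[C@H](C(C)C)[C@@H](OC(=O)[C@@H](C)CC)C1.CN(C)[S+](N(C)C)N(C)C | intermediate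
16 | (1S,3aR,6S,7S,7aR)-1-[(1R)-1-(acetyloxy)ethyl]-4-methylidene-2-oxo-7-(propan-2-yl)octahydro-1H-inden-6-yl (2S)-2-methylbutanoate | C=C1[C@@H]2CC(=O)[C@H]([C@@H](C)OC(C)=O)[C@H]2[C@H](C(C)C)[C@@H](OC(=O)[C@@H](C)CC)C1 | intermediate
17 | (1S,3aR,5S,6R,7S,7aR)-1-[(1R)-1-(acetyloxy)ethyl]-5-hydroxy-4-methylidene-2-oxo-7-(propan-2-yl)octahydro-1H-inden-6-yl (2S)-2-methylbutanoate | C=C1[C@@H]2CC(=O)[C@H]([C@@H](C)OC(C)=O)[C@H]2[C@H](C(C)C)[C@@H](OC(=O)[C@@H](C)CC)[C@H]1O | intermediate
18 | (E)-3-methylpent-2-enoic acid | CC/C(C)=C/C(=O)O | starting material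
19 | (1S,3aR,5S,6R,7S,7aR)-1-[(1R)-1-(acetyloxy)ethyl]-4-methylidene-6-{[(2S)-2-methylbutanoyl]oxy}-2-oxo-7-(propan-2-yl)octahydro-1H-inden-5-yl (2E)-3-methylpent-2-enoate | C=C1[C@@H]2CC(=O)[C@H]([C@@H](C)OC(C)=O)[C@H]2[C@H](C(C)C)[C@@H](OC(=O)[C@@H](C)CC)[C@H]1OC(=O)/C=C(\C)CC | target

## Step count and risks

Total steps: 8. Longest linear sequence: 7 (steps 1, 3, 4, 5, 6, 7, 8).

Most likely to fail:

Step 4 (proposed new photochemical cyclisation). The ketyl may not form or close efficiently, or the enol silane may not survive the acid. The fallback sets out from 8 and uses a thermal, polar ring closure: intramolecular Hosomi–Sakurai allylation (BF3·OEt2, CH2Cl2, −78 °C, high dilution). Its synclinal transition state is expected to give mainly the axial alcohol (3aR,4S,5R,7aR)-2-[(tert-butyldimethylsilyl)oxy]-7-methylidene-4-(propan-2-yl)-3a,4,5,6,7,7a-hexahydro-1H-inden-5-ol F1. Mitsunobu esterification of F1 with 11 (PPh3, DIAD, THF) inverts the carbinol and gives the equatorial ester, returning to the route at 12.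

Step 6 (syn-aldol with in-situ acetylation). The naked aldolate may equilibrate or eliminate, or the syn selectivity may be poor. The fallback sets out from 12: silicon-to-boron exchange (Bu2BOTf, CH2Cl2) and addition of 13 through the closed transition state of the cyclic (E)-boron enolate gives the anti aldol (1S,3aR,6S,7S,7aR)-1-[(1S)-1-hydroxyethyl]-4-methylidene-2-oxo-7-(propan-2-yl)octahydro-1H-inden-6-yl (2S)-2-methylbutanoate F2. Mitsunobu reaction of F2 with acetic acid (PPh3, DIAD) installs the acetate with inversion at C1', returning to the route at 16.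

Step 7 (SeO2 allylic oxidation). The C5 methylene is deactivated by the neighbouring ester, and the ring-fusion C–H competes. The fallback sets out from 16: allylic oxidation to the ketone (Rh2(cap)4 cat., t-BuOOH) gives the enone (1S,3aR,6R,7S,7aR)-1-[(1R)-1-(acetyloxy)ethyl]-4-methylidene-2,5-dioxo-7-(propan-2-yl)octahydro-1H-inden-6-yl (2S)-2-methylbutanoate F3. Luche reduction (NaBH4, CeCl3, MeOH, −78 °C; axial hydride delivery) gives the equatorial alcohol (1S,3aR,5R,6R,7S,7aR)-1-[(1R)-1-(acetyloxy)ethyl]-5-hydroxy-4-methylidene-2-oxo-7-(propan-2-yl)octahydro-1H-inden-6-yl (2S)-2-methylbutanoate F4. Mitsunobu esterification of F4 with 18 inverts C5 and returns to the route at 19, replacing step 8.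

Further compounds
F1 | step 4 | (3aR,4S,5R,7aR)-2-[(tert-butyldimethylsilyl)oxy]-7-methylidene-4-(propan-2-yl)-3a,4,5,6,7,7a-hexahydro-1H-inden-5-ol | C=C1[C@@H]2CC(O[Si](C)(C)C(C)(C)C)=C[C@H]2[C@H](C(C)C)[C@H](O)C1
F2 | step 6 | (1S,3aR,6S,7S,7aR)-1-[(1S)-1-hydroxyethyl]-4-methylidene-2-oxo-7-(propan-2-yl)octahydro-1H-inden-6-yl (2S)-2-methylbutanoate | C=C1[C@@H]2CC(=O)[C@H]([C@H](C)O)[C@H]2[C@H](C(C)C)[C@@H](OC(=O)[C@@H](C)CC)C1
F3 | step 7 | (1S,3aR,6R,7S,7aR)-1-[(1R)-1-(acetyloxy)ethyl]-4-methylidene-2,5-dioxo-7-(propan-2-yl)octahydro-1H-inden-6-yl (2S)-2-methylbutanoate | C=C1[C@@H]2CC(=O)[C@H]([C@@H](C)OC(C)=O)[C@H]2[C@H](C(C)C)[C@@H](OC(=O)[C@@H](C)CC)C1=O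
F4 | step 7 | (1S,3aR,5R,6R,7S,7aR)-1-[(1R)-1-(acetyloxy)ethyl]-5-hydroxy-4-methylidene-2-oxo-7-(propan-2-yl)octahydro-1H-inden-6-yl (2S)-2-methylbutanoate | C=C1[C@@H]2CC(=O)[C@H]([C@@H](C)OC(C)=O)[C@H]2[C@H](C(C)C)[C@@H](OC(=O)[C@@H](C)CC)[C@@H]1O
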